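**Plan**
- Cuts: the 2-O-acyl and 6-O-silyl masks come off first. Then the O1–C2 bond of the five-membered ring B is cut to an achiral 1-(2-hydroxyaryl)-1,2-dione, the C2 carbonyl oxygen is removed, and last the C2–C1' bond between the acetophenone methyl carbon and the farnesyl chain is cut.
- Forward: ring A is bought as 2,4-dihydroxyacetophenone. The farnesyl chain is joined to its dianion, the new alpha-methylene is raised to a ketone in two steps, and ring B closes last, in the key step.
- Enabling feature: C2 is a hemiketal carbon held between O1 and the C3 ketone. Breaking O1–C2 leaves a planar carbonyl carbon beside a free phenol on C7a, so both C2 configurations interconvert through one achiral dione.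
- Stereochemistry: the only stereocentre, C2 (R), is set by a chiral isothiourea that acylates one hemiketal enantiomer. The two E alkenes come in with (2E,6E)-farnesol.
- End game: the silyl ether is removed while C2 is still locked as its ester. The ester goes last, by acyl–oxygen cleavage in a neutral, water-free medium.

Key step: step 6

Assumption 1: ring opening of the free hemiketal needs a base (loss of the C2–OH proton with expulsion of the O1 phenoxide), so the target is taken to hold its configuration in neutral or faintly acidic aprotic media at or below room temperature and is kept away from base once freed.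

Assumption 2: HyperBTM, that is cis-3-isopropyl-2-phenyl-3,4-dihydro-2H-benzo[4,5]thiazolo[3,2-a]pyrimidine, is used as whichever enantiomer acylates the (2R)-hemiketal faster; the two are equally available, and a trial run shows the sense.

**Step 1**
Reactants: 1 (2E,6E)-farnesol
Product: 2 (2E,6E)-farnesyl bromide
Conditions: PBr3 (0.4 equiv), Et2O, 0 °C, dark; used crude at once
Reagents that add atoms: PBr3, BrP(Br)Br
Why: Bromination of a primary allylic alcohol with PBr3 (SN2 on the phosphite ester) is the standard entry to this bromide and at 0 °C should leave both E alkenes and the allylic position untransposed.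

**Step 2**
Reactants: 3 2,4-dihydroxyacetophenone
Product: 4 1-[4-(tert-butyldimethylsilyloxy)-2-hydroxyphenyl]ethan-1-one
Conditions: TBSCl (1.05 equiv), imidazole, CH2Cl2, 0 °C to rt
Reagents that add atoms: TBSCl, CC(C)(C)[Si](C)(C)Cl
Why: In this selective silyl chloride–imidazole silylation the 2-OH is tied up in a hydrogen bond to the acetyl carbonyl, so only the free 4-OH should react.

**Step 3**
Reactants: 4 1-[4-(tert-butyldimethylsilyloxy)-2-hydroxyphenyl]ethan-1-one; 2 (2E,6E)-farnesyl bromide
Product: 5 (4E,8E)-1-[4-(tert-butyldimethylsilyloxy)-2-hydroxyphenyl]-5,9,13-trimethyltetradeca-4,8,12-trien-1-one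
Conditions: 4 (1.2 equiv), LiN(iPr)2 (2.1 equiv per 4), THF, −78 to −20 °C; then 2, −78 to 0 °C; AcOH quench
Reagents that add atoms: none
Why: In this phenoxide–enolate dianion C-alkylation the methyl ketone enolate made by the second deprotonation is by far the stronger nucleophile and displaces the primary allylic bromide by SN2 with the alkene geometry kept, while the small excess of 4 limits double alkylation.

**Step 4**
Reactants: 5 (4E,8E)-1-[4-(tert-butyldimethylsilyloxy)-2-hydroxyphenyl]-5,9,13-trimethyltetradeca-4,8,12-trien-1-one
Product: 6 racemic (4E,8E)-2-hydroxy-1-[4-(tert-butyldimethylsilyloxy)-2-hydroxyphenyl]-5,9,13-trimethyltetradeca-4,8,12-trien-1-one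
Conditions: NaN(SiMe3)2 (2.2 equiv), THF, −78 °C; 2-(phenylsulfonyl)-3-phenyloxaziridine (1.3 equiv), −78 °C; AcOH quench
Reagents that add atoms: 2-(phenylsulfonyl)-3-phenyloxaziridine, O=S(=O)(c1ccccc1)N1OC1c1ccccc1
Why: In the Davis enolate hydroxylation the N-sulfonyloxaziridine passes oxygen to the sodium enolate at −78 °C, where trisubstituted alkenes are not epoxidised, and the new carbinol centre is racemic and is erased in step 5.

**Step 5**
Reactants: 6 racemic (4E,8E)-2-hydroxy-1-[4-(tert-butyldimethylsilyloxy)-2-hydroxyphenyl]-5,9,13-trimethyltetradeca-4,8,12-trien-1-one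
Product: 7 (4E,8E)-1-[4-(tert-butyldimethylsilyloxy)-2-hydroxyphenyl]-5,9,13-trimethyltetradeca-4,8,12-triene-1,2-dione
Conditions: Dess–Martin periodinane (1.3 equiv), CH2Cl2, 0 °C to rt
Reagents that add atoms: none
Why: Dess–Martin oxidation of an alpha-hydroxy ketone to the 1,2-diketone runs without base, so the triene, the silyl ether, the chelated phenol and the doubly activated chain C3 methylene should survive, and 7 (written in its open form) is expected to rest largely as its ring-closed racemic hemiketal tautomer.

**Step 6**
Reactants: 7 (4E,8E)-1-[4-(tert-butyldimethylsilyloxy)-2-hydroxyphenyl]-5,9,13-trimethyltetradeca-4,8,12-triene-1,2-dione; 8 isobutyric anhydride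
Product: 10 (2S)-6-(tert-butyldimethylsilyloxy)-3-oxo-2-[(2E,6E)-3,7,11-trimethyldodeca-2,6,10-trien-1-yl]-2,3-dihydro-1-benzofuran-2-yl 2-methylpropanoate, via 6-O-silyl (2R)-hemiketal 9 (not isolated)
Conditions: HyperBTM (10 mol %, enantiomer giving (2S)-10), 8 (1.5 equiv), iPr2NEt (1.5 equiv), PhMe, 0 °C
Reagents that add atoms: none
Why: The amine and the isobutyrate ion keep 7 in fast exchange with both enantiomers of its ring-closed hemiketal, while the isothiourea is N-acylated by 8 to an acyl isothiouronium isobutyrate that hands its acyl group to the C2 hydroxyl of 9, the carboxylate acting as proton shuttle. The closest known reaction type is the isothiourea-catalysed acylative dynamic kinetic resolution of tetrasubstituted lactols that carry a carbonyl group next to the lactol carbon, an outgrowth of the kinetic resolution of tertiary alpha-carbonyl alcohols with the same catalysts. Ring B closes by 5-exo-trig addition of the phenolic oxygen on C7a (the future O1) to the C2 ketone of the dione. C2 is controlled by the catalyst alone: the C3 carbonyl oxygen is expected to dock on the cationic isothiouronium face, so that the flat benzo-fused O1 side and the farnesyl methylene fall into unlike quadrants set by the phenyl and isopropyl groups of the chosen catalyst enantiomer and only the (2R)-hemiketal offers its hydroxyl to the acyl carbon, the descriptor of 10 reading S merely because the acyloxy group outranks O1. The step needs ring–chain exchange to outrun acylation of the mismatched enantiomer, which the good phenoxide leaving group and the strongly electrophilic 1,2-dione should secure, and once acylated C2 has no hydroxyl proton left and cannot reopen, so the pool empties into 10. It also needs acylation at the hemiketal hydroxyl and not at the phenol of 7, which is secured by the small share of open form, by the hydrogen bond of that phenol to the C1 ketone and by the silyl cap on the other phenol, while the branched anhydride, the hindered amine and the low temperature hold back uncatalysed acylation and enolisation of the chain C3 methylene.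

**Step 7**
Reactants: 10 (2S)-6-(tert-butyldimethylsilyloxy)-3-oxo-2-[(2E,6E)-3,7,11-trimethyldodeca-2,6,10-trien-1-yl]-2,3-dihydro-1-benzofuran-2-yl 2-methylpropanoate
Product: 11 (2S)-6-hydroxy-3-oxo-2-[(2E,6E)-3,7,11-trimethyldodeca-2,6,10-trien-1-yl]-2,3-dihydro-1-benzofuran-2-yl 2-methylpropanoate
Conditions: Bu4NF/AcOH (1:1, 1.2 equiv), THF, 0 °C
Reagents that add atoms: none
Why: Fluoride cleavage of an aryl silyl ether should be fast here because the leaving phenoxide is para to the C3 ketone, acetic acid buffers the fluoride so that the ketal ester is left alone, and C2 still lacks a free hydroxyl and cannot epimerise.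

**Step 8**
Reactants: 11 (2S)-6-hydroxy-3-oxo-2-[(2E,6E)-3,7,11-trimethyldodeca-2,6,10-trien-1-yl]-2,3-dihydro-1-benzofuran-2-yl 2-methylpropanoate
Product: 12 (2R)-2,6-dihydroxy-2-[(2E,6E)-3,7,11-trimethyldodeca-2,6,10-trien-1-yl]-1-benzofuran-3(2H)-one
Conditions: immobilised Candida antarctica lipase A, n-BuOH (5 equiv), MTBE, 25 °C; filtration, concentration below 25 °C, base-free handling
Reagents that add atoms: none
Why: Lipase-catalysed transesterification (alcoholysis) breaks the acyl–oxygen bond through a serine acyl-enzyme, so the C2–O bond and the spatial arrangement at C2 stay untouched, lipase A of Candida antarctica being the hydrolase known to accept esters of tertiary alcohols, and the neutral water-free ether medium offers no base for opening O1–C2 in the freed hemiketal.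

**Compound list**
1 | (2E,6E)-farnesol | CC(C)=CCC/C(C)=C/CC/C(C)=C/CO | starting material
2 | (2E,6E)-farnesyl bromide | CC(C)=CCC/C(C)=C/CC/C(C)=C/CBr | intermediate
3 | 2,4-dihydroxyacetophenone | CC(=O)c1ccc(O)cc1O | starting material
4 | 1-[4-(tert-butyldimethylsilyloxy)-2-hydroxyphenyl]ethan-1-one | CC(=O)c1ccc(O[Si](C)(C)C(C)(C)C)cc1O | intermediate
5 | (4E,8E)-1-[4-(tert-butyldimethylsilyloxy)-2-hydroxyphenyl]-5,9,13-trimethyltetradeca-4,8,12-trien-1-one | CC(C)=CCC/C(C)=C/CC/C(C)=C/CCC(=O)c1ccc(O[Si](C)(C)C(C)(C)C)cc1O | intermediate
6 | racemic (4E,8E)-2-hydroxy-1-[4-(tert-butyldimethylsilyloxy)-2-hydroxyphenyl]-5,9,13-trimethyltetradeca-4,8,12-trien-1-one | CC(C)=CCC/C(C)=C/CC/C(C)=C/CC(O)C(=O)c1ccc(O[Si](C)(C)C(C)(C)C)cc1O | intermediate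
7 | (4E,8E)-1-[4-(tert-butyldimethylsilyloxy)-2-hydroxyphenyl]-5,9,13-trimethyltetradeca-4,8,12-triene-1,2-dione (open tautomer; equilibrates with both enantiomers of the hemiketal) | CC(C)=CCC/C(C)=C/CC/C(C)=C/CC(=O)C(=O)c1ccc(O[Si](C)(C)C(C)(C)C)cc1O | intermediate
8 | isobutyric anhydride | CC(C)C(=O)OC(=O)C(C)C | starting material
9 | (2R)-6-(tert-butyldimethylsilyloxy)-2-hydroxy-2-[(2E,6E)-3,7,11-trimethyldodeca-2,6,10-trien-1-yl]-1-benzofuran-3(2H)-one (matched hemiketal, not isolated) | CC(C)=CCC/C(C)=C/CC/C(C)=C/C[C@@]1(O)Oc2cc(O[Si](C)(C)C(C)(C)C)ccc2C1=O | intermediate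
10 | (2S)-6-(tert-butyldimethylsilyloxy)-3-oxo-2-[(2E,6E)-3,7,11-trimethyldodeca-2,6,10-trien-1-yl]-2,3-dihydro-1-benzofuran-2-yl 2-methylpropanoate | CC(C)=CCC/C(C)=C/CC/C(C)=C/C[C@@]1(OC(=O)C(C)C)Oc2cc(O[Si](C)(C)C(C)(C)C)ccc2C1=O | intermediate
11 | (2S)-6-hydroxy-3-oxo-2-[(2E,6E)-3,7,11-trimethyldodeca-2,6,10-trien-1-yl]-2,3-dihydro-1-benzofuran-2-yl 2-methylpropanoate | CC(C)=CCC/C(C)=C/CC/C(C)=C/C[C@@]1(OC(=O)C(C)C)Oc2cc(O)ccc2C1=O | intermediate
12 | (2R)-2,6-dihydroxy-2-[(2E,6E)-3,7,11-trimethyldodeca-2,6,10-trien-1-yl]-1-benzofuran-3(2H)-one | CC(C)=CCC/C(C)=C/CC/C(C)=C/C[C@@]1(O)Oc2cc(O)ccc2C1=O | target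

Total step count: 8. Longest linear sequence: 7 steps (steps 1 or 2, then 3 to 8).

**Steps most likely to fail**

Step 6. The catalyst may tell the two hemiketal enantiomers apart too poorly. Acyl transfer to the phenol of the open form may compete, or the amine may shift the chain C4–C5 alkene of the open form into conjugation with the dione. The fallback sets out from 7 and comes back at 10. Compound 7 is acylated with 8 under achiral DMAP catalysis (iPr2NEt, CH2Cl2, 0 °C) to the racemic ketal isobutyrate F1. F1 is configurationally locked, so it is split by preparative supercritical-fluid chromatography on a polysaccharide chiral phase into 10 and the (2R)-ketal isobutyrate F2. DMAP-catalysed methanolysis sends F2 back to 7 for another pass.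

Step 8. The lipase may refuse the crowded tertiary ketal ester. Turnover may also be so slow that the freed hemiketal loses configurational purity by ring opening while it waits. The fallback sets out from 7 and comes back at 12, and it swaps the enzyme for an acyl group that removes itself. Step 6 is run with 4-azidobutanoic anhydride F3 (made from the commercial acid with DCC) in place of 8 to give the (2S)-ketal 4-azidobutanoate F4. Buffered desilylation as in step 7 gives the 6-hydroxy (2S)-ketal 4-azidobutanoate F5. Staudinger reduction (PPh3, THF/H2O, 0 °C) then unmasks a primary amine that closes on its own ester carbonyl by 5-exo-trig lactamisation, the known assisted cleavage of 4-azidobutanoates. This releases 12 by acyl–oxygen scission without an external nucleophile or base.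

Step 3. Proton exchange between the dianion and the first-formed product may lead to double alkylation. The phenoxide may be O-alkylated, or the labile bromide may decompose before it is consumed. The fallback sets out from 1 and comes back at 5, and it replaces the hard enolate by a soft one with a single acidic C–H. Compound 1 is turned into (2E,6E)-farnesyl methyl carbonate F6 (ClCO2Me, pyridine, CH2Cl2). A Tsuji–Trost allylation of commercial 4,7-dihydroxycoumarin with F6, under the zerovalent palladium catalyst Pd(PPh3)4 in THF, places the chain through its less hindered terminus on C3 and gives 3-[(2E,6E)-farnesyl]-4,7-dihydroxycoumarin F7. Aqueous NaOH at reflux followed by acidification opens the lactone and decarboxylates the beta-keto acid to (4E,8E)-1-(2,4-dihydroxyphenyl)-5,9,13-trimethyltetradeca-4,8,12-trien-1-one F8. Selective 4-O-silylation as in step 2 then gives 5.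

**Further compounds**
F1 | step 6 | racemic 6-(tert-butyldimethylsilyloxy)-3-oxo-2-[(2E,6E)-farnesyl]-2,3-dihydro-1-benzofuran-2-yl 2-methylpropanoate | CC(C)=CCC/C(C)=C/CC/C(C)=C/CC1(OC(=O)C(C)C)Oc2cc(O[Si](C)(C)C(C)(C)C)ccc2C1=O
F2 | step 6 | (2R)-6-(tert-butyldimethylsilyloxy)-3-oxo-2-[(2E,6E)-farnesyl]-2,3-dihydro-1-benzofuran-2-yl 2-methylpropanoate | CC(C)=CCC/C(C)=C/CC/C(C)=C/C[C@]1(OC(=O)C(C)C)Oc2cc(O[Si](C)(C)C(C)(C)C)ccc2C1=O
F3 | step 8 | 4-azidobutanoic anhydride | [N-]=[N+]=NCCCC(=O)OC(=O)CCCN=[N+]=[N-]
F4 | step 8 | (2S)-6-(tert-butyldimethylsilyloxy)-3-oxo-2-[(2E,6E)-farnesyl]-2,3-dihydro-1-benzofuran-2-yl 4-azidobutanoate | CC(C)=CCC/C(C)=C/CC/C(C)=C/C[C@@]1(OC(=O)CCCN=[N+]=[N-])Oc2cc(O[Si](C)(C)C(C)(C)C)ccc2C1=O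
F5 | step 8 | (2S)-6-hydroxy-3-oxo-2-[(2E,6E)-farnesyl]-2,3-dihydro-1-benzofuran-2-yl 4-azidobutanoate | CC(C)=CCC/C(C)=C/CC/C(C)=C/C[C@@]1(OC(=O)CCCN=[N+]=[N-])Oc2cc(O)ccc2C1=O
F6 | step 3 | (2E,6E)-farnesyl methyl carbonate | CC(C)=CCC/C(C)=C/CC/C(C)=C/COC(=O)OC
F7 | step 3 | 3-[(2E,6E)-farnesyl]-4,7-dihydroxycoumarin | CC(C)=CCC/C(C)=C/CC/C(C)=C/Cc1c(O)c2ccc(O)cc2oc1=O
F8 | step 3 | (4E,8E)-1-(2,4-dihydroxyphenyl)-5,9,13-trimethyltetradeca-4,8,12-trien-1-one | CC(C)=CCC/C(C)=C/CC/C(C)=C/CCC(=O)c1ccc(O)cc1O
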